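**Plan**

1. Retrosynthesis: the four silyl ethers come off first. The dienone ring is then cut at C9=C10 (dehydrogenation) and at C6=C7 and C5–C10 (annulation of a C5 aldehyde with 1-methoxybut-3-en-2-one).
2. The tetrahydrofuran is cut at O2–C3 and C5–C1. C3 carries an electron-rich aryl donor and C5 can carry two ester acceptors, so C3–C4–C5 is a donor–acceptor cyclopropane and O2=C1 is the carbonyl group of an α-aryloxy aldehyde. Numbering is that of 2-oxaspiro[4.5]decane: C1 side chain C1′–C2′, O2, C3 aryl, C4 CH2OH, C5 spiro, C6=C7(OMe), C8=O, C9=C10.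
3. The aldehyde is cut at C1′–OAr (Mitsunobu). The cyclopropane is cut at both bonds to C5 (enal plus bromomalonate).
4. Forward: cyclopropane (steps 1–4) and aldehyde (steps 5–9); tetrahydrofuran ring (step 10); C5 diester to C5 aldehyde with inversion of C3 (steps 11–15); cyclohexenone ring on C5 (step 16); dienone (step 17); desilylation (step 18).
5. Stereochemistry: C4 from the prolinol catalyst; C1′ from methyl (R)-glycerate by Mitsunobu inversion; C3 (inversion) and C1 (2,5-cis closure) in the annulation; C3 then inverted under thermodynamic control through the quinone methide; C5 by attack anti to the C1 and C4 substituents.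

Key step: step 10

Remark: locants C1–C10, C1′ and C2′ are those of the 2-oxaspiro[4.5]decane skeleton of the target and are used for all intermediates; TBDPS = tert-butyldiphenylsilyl, TIPS = triisopropylsilyl, TBS = tert-butyldimethylsilyl, Piv = pivaloyl; after the dealkoxycarbonylation C5 is assumed to be a mixture of epimers that converge when C5 becomes trigonal in the annulation, and the epimer with the C5 carbonyl group trans to both neighbours is the one drawn.

**Route**

Step 1
Reactants: 1 coniferaldehyde, (E)-3-(4-hydroxy-3-methoxyphenyl)prop-2-enal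
Product: 2 coniferaldehyde pivalate, (E)-2-methoxy-4-(3-oxoprop-1-en-1-yl)phenyl pivalate
Conditions: PivCl, Et3N, DMAP (cat.), CH2Cl2, 0 °C → rt
Reagents that add atoms: pivaloyl chloride, CC(C)(C)C(=O)Cl
Why: DMAP-catalysed O-acylation of the phenol gives a hindered ester that tolerates the secondary-amine catalyst and the borohydride of the next steps and later tempers the aryl group as a donor.

Step 2
Reactants: 2 coniferaldehyde pivalate; 3 dimethyl bromomalonate
Product: 4 dimethyl (2R,3S)-2-formyl-3-[3-methoxy-4-(pivaloyloxy)phenyl]cyclopropane-1,1-dicarboxylate (trans)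
Conditions: (S)-α,α-diphenylprolinol trimethylsilyl ether (20 mol%), 2,6-lutidine, CH2Cl2, 0 °C → rt
Reagents that add atoms: none
Why: Organocatalytic Michael-initiated ring closure of an enal (iminium-activated addition of the bromomalonate, then intramolecular enamine α-alkylation, 3-exo-tet), in which the diphenyl(silyloxy)methyl group shields one face of the E-iminium ion so that the malonate adds to the other face of the β-carbon (3S) and closure trans to the aryl group fixes the neighbouring centre (2R).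

Step 3
Reactants: 4 formyl cyclopropane diester
Product: 5 dimethyl (2R,3S)-2-(hydroxymethyl)-3-[3-methoxy-4-(pivaloyloxy)phenyl]cyclopropane-1,1-dicarboxylate
Conditions: NaBH4, MeOH/CH2Cl2, −20 °C; AcOH quench
Reagents that add atoms: none
Why: Borohydride reduces the aldehyde much faster than the esters or the aryl pivalate, and the cold, buffered quench should keep the new alkoxide from lactonising onto the cis ester, with no stereocentre touched.

Step 4
Reactants: 5 hydroxymethyl cyclopropane diester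
Product: 6 dimethyl (2R,3S)-2-[(TBDPS-oxy)methyl]-3-[3-methoxy-4-(pivaloyloxy)phenyl]cyclopropane-1,1-dicarboxylate (trans)
Conditions: TBDPSCl, imidazole, CH2Cl2, 0 °C → rt
Reagents that add atoms: tert-butyl(chloro)diphenylsilane, CC(C)(C)[Si](Cl)(c1ccccc1)c1ccccc1
Why: Imidazole-mediated silylation of the primary alcohol installs a silyl ether chosen to withstand the Lewis acid of step 10, the hot chloride of step 11 and the acid of step 13.

Step 5
Reactants: 7 methyl (R)-2,2-dimethyl-1,3-dioxolane-4-carboxylate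
Product: 8 methyl (R)-2,3-dihydroxypropanoate
Conditions: p-TsOH·H2O (cat.), MeOH, rt
Reagents that add atoms: none
Why: Acid-catalysed transketalisation of the acetonide to methanol leaves the ester and the α-stereocentre untouched.

Step 6
Reactants: 8 methyl (R)-2,3-dihydroxypropanoate
Product: 9 methyl (R)-3-(TBDPS-oxy)-2-hydroxypropanoate
Conditions: TBDPSCl (1.05 equiv), imidazole, CH2Cl2, 0 °C
Reagents that add atoms: tert-butyl(chloro)diphenylsilane, CC(C)(C)[Si](Cl)(c1ccccc1)c1ccccc1
Why: The bulky silyl chloride discriminates sterically between the primary and the secondary hydroxyl group (selective monosilylation of a 1,2-diol).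

Step 7
Reactants: 10 dihydroconiferyl alcohol, 4-(3-hydroxypropyl)-2-methoxyphenol
Product: 11 4-[3-(TBDPS-oxy)propyl]-2-methoxyphenol
Conditions: TBDPSCl (1.05 equiv), imidazole, CH2Cl2, 0 °C
Reagents that add atoms: tert-butyl(chloro)diphenylsilane, CC(C)(C)[Si](Cl)(c1ccccc1)c1ccccc1
Why: Silyl chloride with imidazole at low temperature silylates the aliphatic primary alcohol in preference to the hydrogen-bonded guaiacol-type phenol, a known chemoselective protection.

Step 8
Reactants: 9 methyl (R)-3-(TBDPS-oxy)-2-hydroxypropanoate; 11 4-[3-(TBDPS-oxy)propyl]-2-methoxyphenol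
Product: 12 methyl (S)-3-(TBDPS-oxy)-2-{2-methoxy-4-[3-(TBDPS-oxy)propyl]phenoxy}propanoate
Conditions: PPh3, DIAD, toluene, 0 °C → rt
Reagents that add atoms: none
Why: Mitsunobu etherification of an α-hydroxy ester with a phenol proceeds by SN2 displacement of the oxyphosphonium group and therefore inverts C1′ from R to S.

Step 9
Reactants: 12 methyl (S)-2-aryloxy-3-silyloxypropanoate
Product: 13 (S)-3-(TBDPS-oxy)-2-{2-methoxy-4-[3-(TBDPS-oxy)propyl]phenoxy}propanal
Conditions: i-Bu2AlH (1.1 equiv), CH2Cl2, −78 °C; aq. KNaC4H4O6 work-up; used at once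
Reagents that add atoms: none
Why: Partial reduction of an α-aryloxy ester with i-Bu2AlH stops at the chelated tetrahedral aluminate at −78 °C and releases the aldehyde on work-up, the α-centre staying intact when the aldehyde is used directly.

Step 10
Reactants: 6 trans-aryl silyloxymethyl cyclopropane-1,1-diester; 13 (S)-2-aryloxy-3-silyloxypropanal
Product: 14 all-cis tetrahydrofuran-3,3-diester, dimethyl (2S,4R,5R)-4-[(TBDPS-oxy)methyl]-5-[3-methoxy-4-(pivaloyloxy)phenyl]-2-[(1S)-2-(TBDPS-oxy)-1-{2-methoxy-4-[3-(TBDPS-oxy)propyl]phenoxy}ethyl]oxolane-3,3-dicarboxylate (C1, C3 and C4 substituents all cis)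
Conditions: Sn(OTf)2 (10 mol%), 4 Å MS, CH2Cl2, 0 °C → rt
Reagents that add atoms: none
Why: Sn(OTf)2 chelates the two ester carbonyl groups on C5 and polarises the C3–C5 bond; the carbonyl oxygen of 13 then attacks the benzylic carbon C3 from the rear in an SN2-like opening of the tight ion pair (O2–C3), and the malonate carbon of the zwitterion adds to the oxocarbenium carbon (C5–C1). The closest known reaction is the Lewis-acid [3+2] annulation of aryl cyclopropane-1,1-diesters with aldehydes, which is known for trans-2,3-disubstituted cyclopropanes and for aliphatic aldehydes. The only ring formed is the tetrahydrofuran C1–O2–C3–C4–C5, closed by an aldol-type attack of the enolate carbon on the ring-embedded oxocarbenium ion, formally 5-(enolexo)-endo-trig. C3 is set by stereospecific inversion of the benzylic centre of 6 and so ends cis to the untouched C4 substituent, while C1 is set in the ring closure by C3: the E-oxocarbenium ion closes through an envelope with the C1 side chain and the C3 aryl group pseudo-equatorial (2,5-cis), so that the configuration of C4 is relayed through C3 to C1 and the C1′ centre of the aldehyde is only carried along. The step needs attack at C3 and not at C4 (secured by the aryl donor), inversion instead of free ionisation (secured by the pivalate, which tempers the donor), and survival of the α-aryloxy centre of 13 (secured by a catalytic amount of a mild divalent tin triflate at or below room temperature).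

Step 11
Reactants: 14 all-cis tetrahydrofuran-3,3-diester
Product: 15 all-cis tetrahydrofuran C5 monoester (aryl pivalate)
Conditions: LiCl, H2O, DMSO, 140 °C
Reagents that add atoms: none
Why: Krapcho dealkoxycarbonylation (chloride SN2 at an ester methyl group, loss of CO2, protonation of the ester enolate) is known for tetrahydrofuran-3,3-diesters, since ring opening of the enolate by β-elimination of O2 is the stereoelectronically disfavoured reverse of a 5-endo-trig closure, and the configuration of the new C5–H is of no consequence.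

Step 12
Reactants: 15 all-cis monoester (aryl pivalate)
Product: 16 all-cis monoester with free phenol
Conditions: K2CO3 (0.3 equiv), MeOH/THF, rt
Reagents that add atoms: none
Why: Base-catalysed methanolysis (transesterification) of the aryl ester frees the phenol, while exchange at the methyl ester is degenerate and the silyl ethers are stable.

Step 13
Reactants: 16 all-cis monoester with free phenol
Product: 17 C3-inverted phenol (aryl trans to the C4 substituent and trans to the C1 side chain)
Conditions: CF3CO2H (2 equiv), dry CH2Cl2, 0 °C → rt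
Reagents that add atoms: none
Why: Acid-catalysed epimerisation of a 2-(4-hydroxyaryl)tetrahydrofuran, known for tetrahydrofuran and furofuran lignans, in which protonation of O2 lets the para-hydroxyl group expel the ring oxygen to a protonated quinone methide and reversible 5-exo re-addition of the C1 hydroxyl group settles C3 in the more stable configuration with the aryl group trans to the C4 substituent (thermodynamic control).

Step 14
Reactants: 17 C3-inverted phenol
Product: 18 aryl triisopropylsilyl ether of the C3-inverted monoester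
Conditions: TIPSCl, imidazole, DMF, rt
Reagents that add atoms: chloro(triisopropyl)silane, CC(C)[Si](Cl)(C(C)C)C(C)C
Why: Imidazole-mediated silylation masks the phenol against the hydride, the enamine chemistry, the amide base and the divalent palladium of steps 15–17 with a group that falls together with the other silyl ethers at the end.

Step 15
Reactants: 18 silylated C5 methyl ester
Product: 19 C5 aldehyde (tetrahydrofuran-3-carbaldehyde)
Conditions: i-Bu2AlH (1.2 equiv), CH2Cl2, −78 °C; aq. KNaC4H4O6 work-up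
Reagents that add atoms: none
Why: Partial reduction of the ester with i-Bu2AlH at −78 °C is helped by chelation of the β-oxygen O2 in the tetrahedral aluminate, which collapses to the aldehyde only on work-up.

Step 16
Reactants: 19 C5 aldehyde; 20 1-methoxybut-3-en-2-one
Product: 23 spiro 2-methoxycyclohex-2-enone (7-methoxy-2-oxaspiro[4.5]dec-6-en-8-one core), via pyrrolidine enamine 21 (not isolated), via keto aldehyde 22 (not isolated)
Conditions: pyrrolidine (1.2 equiv), 4 Å MS, toluene, rt, concentrate; 20 (2 equiv), MeCN, rt → 50 °C; then AcOH/NaOAc/H2O, 70 °C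
Reagents that add atoms: none
Why: Stork enamine variant of the Robinson annulation, the standard route from α-branched aldehydes to 4,4-disubstituted cyclohexenones, in which the enamine adds to the vinyl ketone (C5–C10) on the face of C5 opposite to the two flanking substituents on C1 and C4, which sets the spiro centre, and the methoxy-bearing α-carbon of the ketone then condenses with the aldehyde under the acetate buffer (C6=C7, 6-(enolexo)-exo-trig aldol and dehydration), the only enolisation mode that can close a six-membered ring.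

Step 17
Reactants: 23 spiro 2-methoxycyclohex-2-enone
Product: 25 silylated spirodienone (7-methoxy-2-oxaspiro[4.5]deca-6,9-dien-8-one core), via trimethylsilyl dienol ether 24 (not isolated)
Conditions: LiN(SiMe3)2, Me3SiCl, THF, −78 °C; then Pd(OAc)2 (1.2 equiv), MeCN, rt
Reagents that add atoms: none
Why: Saegusa–Ito dehydrogenation, in which kinetic deprotonation at C9 (the only enolisable position) and O-silylation give the cross-conjugated silyl dienol ether and divalent palladium converts it by β-hydride elimination into the C9=C10 double bond without an oxidant that would attack the electron-rich arenes or the benzylic ether.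

Step 18
Reactants: 25 silylated spirodienone
Product: 26 target, (1S,3S,4R,5S)-3-(4-hydroxy-3-methoxyphenyl)-4-(hydroxymethyl)-1-{(1S)-2-hydroxy-1-[4-(3-hydroxypropyl)-2-methoxyphenoxy]ethyl}-7-methoxy-2-oxaspiro[4.5]deca-6,9-dien-8-one
Conditions: Bu4NF, AcOH (1:1, excess), THF, 0 °C → rt
Reagents that add atoms: none
Why: Fluoride cleaves the three primary silyl ethers and the aryl silyl ether through Si–F bond formation, and the acetic acid buffer keeps phenoxide and alkoxides from adding to the cross-conjugated dienone.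

**Compound list**

1 | coniferaldehyde, (E)-3-(4-hydroxy-3-methoxyphenyl)prop-2-enal | COc1cc(/C=C/C=O)ccc1O | starting material
2 | (E)-2-methoxy-4-(3-oxoprop-1-en-1-yl)phenyl pivalate | COc1cc(/C=C/C=O)ccc1OC(=O)C(C)(C)C | intermediate
3 | dimethyl bromomalonate | COC(=O)C(Br)C(=O)OC | starting material
4 | dimethyl (2R,3S)-2-formyl-3-[3-methoxy-4-(pivaloyloxy)phenyl]cyclopropane-1,1-dicarboxylate | COC(=O)C1(C(=O)OC)[C@H](C=O)[C@H]1c1ccc(OC(=O)C(C)(C)C)c(OC)c1 | intermediate
5 | dimethyl (2R,3S)-2-(hydroxymethyl)-3-[3-methoxy-4-(pivaloyloxy)phenyl]cyclopropane-1,1-dicarboxylate | COC(=O)C1(C(=O)OC)[C@H](CO)[C@H]1c1ccc(OC(=O)C(C)(C)C)c(OC)c1 | intermediate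
6 | dimethyl (2R,3S)-2-[(TBDPS-oxy)methyl]-3-[3-methoxy-4-(pivaloyloxy)phenyl]cyclopropane-1,1-dicarboxylate | COC(=O)C1(C(=O)OC)[C@H](CO[Si](c2ccccc2)(c2ccccc2)C(C)(C)C)[C@H]1c1ccc(OC(=O)C(C)(C)C)c(OC)c1 | intermediate
7 | methyl (R)-2,2-dimethyl-1,3-dioxolane-4-carboxylate | COC(=O)[C@H]1COC(C)(C)O1 | starting material
8 | methyl (R)-2,3-dihydroxypropanoate | COC(=O)[C@H](O)CO | intermediate
9 | methyl (R)-3-(TBDPS-oxy)-2-hydroxypropanoate | COC(=O)[C@H](O)CO[Si](c1ccccc1)(c1ccccc1)C(C)(C)C | intermediate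
10 | dihydroconiferyl alcohol, 4-(3-hydroxypropyl)-2-methoxyphenol | COc1cc(CCCO)ccc1O | starting material
11 | 4-[3-(TBDPS-oxy)propyl]-2-methoxyphenol | COc1cc(CCCO[Si](c2ccccc2)(c2ccccc2)C(C)(C)C)ccc1O | intermediate
12 | methyl (S)-3-(TBDPS-oxy)-2-{2-methoxy-4-[3-(TBDPS-oxy)propyl]phenoxy}propanoate | COC(=O)[C@H](CO[Si](c1ccccc1)(c1ccccc1)C(C)(C)C)Oc1ccc(CCCO[Si](c2ccccc2)(c2ccccc2)C(C)(C)C)cc1OC | intermediate
13 | (S)-3-(TBDPS-oxy)-2-{2-methoxy-4-[3-(TBDPS-oxy)propyl]phenoxy}propanal | O=C[C@H](CO[Si](c1ccccc1)(c1ccccc1)C(C)(C)C)Oc1ccc(CCCO[Si](c2ccccc2)(c2ccccc2)C(C)(C)C)cc1OC | intermediate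
14 | dimethyl (2S,4R,5R)-4-[(TBDPS-oxy)methyl]-5-[3-methoxy-4-(pivaloyloxy)phenyl]-2-[(1S)-2-(TBDPS-oxy)-1-{2-methoxy-4-[3-(TBDPS-oxy)propyl]phenoxy}ethyl]oxolane-3,3-dicarboxylate (all-cis) | COC(=O)C1(C(=O)OC)[C@H](CO[Si](c2ccccc2)(c2ccccc2)C(C)(C)C)[C@H](c2ccc(OC(=O)C(C)(C)C)c(OC)c2)O[C@@H]1[C@H](CO[Si](c1ccccc1)(c1ccccc1)C(C)(C)C)Oc1ccc(CCCO[Si](c2ccccc2)(c2ccccc2)C(C)(C)C)cc1OC | intermediate
15 | methyl (2S,3S,4R,5R)-oxolane-3-carboxylate with the substituents of 14 (aryl pivalate; C1, C3, C4 substituents cis, ester trans to its neighbours; C5 epimer drawn, see remark) | COC(=O)[C@H]1[C@H](CO[Si](c2ccccc2)(c2ccccc2)C(C)(C)C)[C@H](c2ccc(OC(=O)C(C)(C)C)c(OC)c2)O[C@@H]1[C@H](CO[Si](c1ccccc1)(c1ccccc1)C(C)(C)C)Oc1ccc(CCCO[Si](c2ccccc2)(c2ccccc2)C(C)(C)C)cc1OC | intermediate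
16 | methyl (2S,3S,4R,5R)-5-(4-hydroxy-3-methoxyphenyl)oxolane-3-carboxylate with the C2 and C4 substituents of 15 (free phenol, aryl still cis to the C4 substituent) | COC(=O)[C@H]1[C@H](CO[Si](c2ccccc2)(c2ccccc2)C(C)(C)C)[C@H](c2ccc(O)c(OC)c2)O[C@@H]1[C@H](CO[Si](c1ccccc1)(c1ccccc1)C(C)(C)C)Oc1ccc(CCCO[Si](c2ccccc2)(c2ccccc2)C(C)(C)C)cc1OC | intermediate
17 | methyl (2S,3S,4R,5S)-5-(4-hydroxy-3-methoxyphenyl)oxolane-3-carboxylate with the C2 and C4 substituents of 15 (aryl trans to the C4 substituent) | COC(=O)[C@H]1[C@H](CO[Si](c2ccccc2)(c2ccccc2)C(C)(C)C)[C@@H](c2ccc(O)c(OC)c2)O[C@@H]1[C@H](CO[Si](c1ccccc1)(c1ccccc1)C(C)(C)C)Oc1ccc(CCCO[Si](c2ccccc2)(c2ccccc2)C(C)(C)C)cc1OC | intermediate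
18 | aryl TIPS ether of 17, methyl (2S,3S,4R,5S)-5-[3-methoxy-4-(TIPS-oxy)phenyl]oxolane-3-carboxylate with the C2 and C4 substituents of 15 | COC(=O)[C@H]1[C@H](CO[Si](c2ccccc2)(c2ccccc2)C(C)(C)C)[C@@H](c2ccc(O[Si](C(C)C)(C(C)C)C(C)C)c(OC)c2)O[C@@H]1[C@H](CO[Si](c1ccccc1)(c1ccccc1)C(C)(C)C)Oc1ccc(CCCO[Si](c2ccccc2)(c2ccccc2)C(C)(C)C)cc1OC | intermediate
19 | (2S,3S,4R,5S)-oxolane-3-carbaldehyde corresponding to 18 (C5–CHO) | O=C[C@H]1[C@H](CO[Si](c2ccccc2)(c2ccccc2)C(C)(C)C)[C@@H](c2ccc(O[Si](C(C)C)(C(C)C)C(C)C)c(OC)c2)O[C@@H]1[C@H](CO[Si](c1ccccc1)(c1ccccc1)C(C)(C)C)Oc1ccc(CCCO[Si](c2ccccc2)(c2ccccc2)C(C)(C)C)cc1OC | intermediate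
20 | 1-methoxybut-3-en-2-one | COCC(=O)C=C | starting material
21 | pyrrolidine enamine of 19 (C5=CH–N, double-bond geometry not defined) | C1CCN(C1)C=C1[C@H](CO[Si](c2ccccc2)(c2ccccc2)C(C)(C)C)[C@@H](c2ccc(O[Si](C(C)C)(C(C)C)C(C)C)c(OC)c2)O[C@@H]1[C@H](CO[Si](c1ccccc1)(c1ccccc1)C(C)(C)C)Oc1ccc(CCCO[Si](c2ccccc2)(c2ccccc2)C(C)(C)C)cc1OC | intermediate
22 | keto aldehyde, (2S,3R,4R,5S)-3-(4-methoxy-3-oxobutyl)oxolane-3-carbaldehyde corresponding to 19 (CHO cis to the C1 and C4 substituents) | O=C[C@]1(CCC(=O)COC)[C@H](CO[Si](c2ccccc2)(c2ccccc2)C(C)(C)C)[C@@H](c2ccc(O[Si](C(C)C)(C(C)C)C(C)C)c(OC)c2)O[C@@H]1[C@H](CO[Si](c1ccccc1)(c1ccccc1)C(C)(C)C)Oc1ccc(CCCO[Si](c2ccccc2)(c2ccccc2)C(C)(C)C)cc1OC | intermediate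
23 | (1S,3S,4R,5S)-7-methoxy-2-oxaspiro[4.5]dec-6-en-8-one carrying the silylated substituents of 19 | COC1=C[C@]2(CCC1=O)[C@H](CO[Si](c1ccccc1)(c1ccccc1)C(C)(C)C)[C@@H](c1ccc(O[Si](C(C)C)(C(C)C)C(C)C)c(OC)c1)O[C@@H]2[C@H](CO[Si](c1ccccc1)(c1ccccc1)C(C)(C)C)Oc1ccc(CCCO[Si](c2ccccc2)(c2ccccc2)C(C)(C)C)cc1OC | intermediate
24 | trimethylsilyl dienol ether of 23 (C8–OSiMe3, C8=C9, C6=C7) | COC1=C[C@]2(CC=C1O[Si](C)(C)C)[C@H](CO[Si](c1ccccc1)(c1ccccc1)C(C)(C)C)[C@@H](c1ccc(O[Si](C(C)C)(C(C)C)C(C)C)c(OC)c1)O[C@@H]2[C@H](CO[Si](c1ccccc1)(c1ccccc1)C(C)(C)C)Oc1ccc(CCCO[Si](c2ccccc2)(c2ccccc2)C(C)(C)C)cc1OC | intermediate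
25 | (1S,3S,4R,5S)-7-methoxy-2-oxaspiro[4.5]deca-6,9-dien-8-one with three TBDPS ethers and the aryl TIPS ether | COC1=C[C@]2(C=CC1=O)[C@H](CO[Si](c1ccccc1)(c1ccccc1)C(C)(C)C)[C@@H](c1ccc(O[Si](C(C)C)(C(C)C)C(C)C)c(OC)c1)O[C@@H]2[C@H](CO[Si](c1ccccc1)(c1ccccc1)C(C)(C)C)Oc1ccc(CCCO[Si](c2ccccc2)(c2ccccc2)C(C)(C)C)cc1OC | intermediate
26 | CNP0252711.1, (1S,3S,4R,5S)-3-(4-hydroxy-3-methoxyphenyl)-4-(hydroxymethyl)-1-{(1S)-2-hydroxy-1-[4-(3-hydroxypropyl)-2-methoxyphenoxy]ethyl}-7-methoxy-2-oxaspiro[4.5]deca-6,9-dien-8-one | COC1=C[C@]2(C=CC1=O)[C@H](CO)[C@@H](c1ccc(O)c(OC)c1)O[C@@H]2[C@H](CO)Oc1ccc(CCCO)cc1OC | target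

**Step count and risks**

Total: 18 steps. Longest linear sequence: 13 steps (steps 1–4 and 10–18; the glycerate branch, steps 5, 6, 8, 9 and 10–18, is equally long).

Steps most likely to fail:

Step 10. The α-aryloxy aldehyde may enolise at C1′ or lose silanol under the Lewis acid while the pivalate-tempered, doubly substituted cyclopropane opens only slowly, so that the coupling stalls or delivers C1′ epimers. The fallback raises the donor strength of the cyclopropane instead of forcing the conditions. It sets out from 1, which is silylated (TBSCl, imidazole) to (E)-3-[4-(TBS-oxy)-3-methoxyphenyl]prop-2-enal F1. Cyclopropanation as in step 2 gives the formyl cyclopropane diester F2, NaBH4 reduction gives the hydroxymethyl cyclopropane F3, and TBDPSCl gives the aryl silyl ether cyclopropane F4. This electron-rich donor should undergo the same annulation with 13 at −78 to −40 °C (Sn(OTf)2 or SnCl4) to the all-cis tetrahydrofuran diester F5. Krapcho dealkoxycarbonylation then gives the all-cis monoester F6, and K2CO3 in MeOH removes the aryl silyl group selectively, so that the route is rejoined at 16.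

Step 16. Conjugate addition at the hindered C5 enamine may be slower than polymerisation or amine addition of the vinyl ketone, and attack on the wrong face of C5 would give the spiro epimer. The fallback replaces the enamine by a Mukaiyama–Michael addition. It sets out from 19, which Me3SiOTf and Et3N convert into the trimethylsilyl enol ether F8. Lewis-acid-catalysed addition of F8 to 20 (BF3·OEt2, CH2Cl2, −78 °C) and aqueous work-up give keto aldehyde 22, isolated in this variant. Pyrrolidinium acetate in warm toluene then closes and dehydrates 22, and the route is rejoined at 23.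

Step 13. Ionisation in the protic acid may strip silyl ethers or let the benzylic cation be captured by a second molecule or lose the C4 proton before the ring recloses, and equilibration may stop short of complete inversion. The fallback moves the inversion to the silyl-protected stage and to aprotic Lewis-acid conditions. It sets out from 16, which TIPSCl and imidazole convert into the all-cis aryl triisopropylsilyl ether F7. A catalytic amount of BF3·OEt2 in dry CH2Cl2 at −40 °C then ionises the 4-silyloxybenzylic C3–O2 bond reversibly, the known Lewis-acid epimerisation of 2-aryltetrahydrofuran lignans, and the route is rejoined at 18.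

**Further compounds**

F1 | step 10 | (E)-3-[4-(TBS-oxy)-3-methoxyphenyl]prop-2-enal | COc1cc(/C=C/C=O)ccc1O[Si](C)(C)C(C)(C)C
F2 | step 10 | dimethyl (2R,3S)-2-formyl-3-[4-(TBS-oxy)-3-methoxyphenyl]cyclopropane-1,1-dicarboxylate | COC(=O)C1(C(=O)OC)[C@H](C=O)[C@H]1c1ccc(O[Si](C)(C)C(C)(C)C)c(OC)c1
F3 | step 10 | dimethyl (2R,3S)-2-(hydroxymethyl)-3-[4-(TBS-oxy)-3-methoxyphenyl]cyclopropane-1,1-dicarboxylate | COC(=O)C1(C(=O)OC)[C@H](CO)[C@H]1c1ccc(O[Si](C)(C)C(C)(C)C)c(OC)c1
F4 | step 10 | dimethyl (2R,3S)-2-[(TBDPS-oxy)methyl]-3-[4-(TBS-oxy)-3-methoxyphenyl]cyclopropane-1,1-dicarboxylate | COC(=O)C1(C(=O)OC)[C@H](CO[Si](c2ccccc2)(c2ccccc2)C(C)(C)C)[C@H]1c1ccc(O[Si](C)(C)C(C)(C)C)c(OC)c1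
F5 | step 10 | all-cis tetrahydrofuran-3,3-diester as 14 with aryl TBS ether in place of the pivalate | COC(=O)C1(C(=O)OC)[C@H](CO[Si](c2ccccc2)(c2ccccc2)C(C)(C)C)[C@H](c2ccc(O[Si](C)(C)C(C)(C)C)c(OC)c2)O[C@@H]1[C@H](CO[Si](c1ccccc1)(c1ccccc1)C(C)(C)C)Oc1ccc(CCCO[Si](c2ccccc2)(c2ccccc2)C(C)(C)C)cc1OC
F6 | step 10 | all-cis monoester as 15 with aryl TBS ether in place of the pivalate | COC(=O)[C@H]1[C@H](CO[Si](c2ccccc2)(c2ccccc2)C(C)(C)C)[C@H](c2ccc(O[Si](C)(C)C(C)(C)C)c(OC)c2)O[C@@H]1[C@H](CO[Si](c1ccccc1)(c1ccccc1)C(C)(C)C)Oc1ccc(CCCO[Si](c2ccccc2)(c2ccccc2)C(C)(C)C)cc1OC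
F7 | step 13 | all-cis aryl triisopropylsilyl ether of 16 (C3 epimer of 18) | COC(=O)[C@H]1[C@H](CO[Si](c2ccccc2)(c2ccccc2)C(C)(C)C)[C@H](c2ccc(O[Si](C(C)C)(C(C)C)C(C)C)c(OC)c2)O[C@@H]1[C@H](CO[Si](c1ccccc1)(c1ccccc1)C(C)(C)C)Oc1ccc(CCCO[Si](c2ccccc2)(c2ccccc2)C(C)(C)C)cc1OC
F8 | step 16 | trimethylsilyl enol ether of 19 (C5=CH–OSiMe3) | C[Si](C)(C)OC=C1[C@H](CO[Si](c2ccccc2)(c2ccccc2)C(C)(C)C)[C@@H](c2ccc(O[Si](C(C)C)(C(C)C)C(C)C)c(OC)c2)O[C@@H]1[C@H](CO[Si](c1ccccc1)(c1ccccc1)C(C)(C)C)Oc1ccc(CCCO[Si](c2ccccc2)(c2ccccc2)C(C)(C)C)cc1OC
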